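## Structural features

The target 19 is an isoflavan quinone. A chroman (benzene ring A fused to the dihydropyran ring C made of O1, C2, C3, C4, C4a and C8a) carries at C3 a 2,3-dimethoxy-1,4-benzoquinone (ring B, joined through C1'; C2' and C5' are the carbonyl carbons, C3' and C4' bear methoxy groups, C6' bears hydrogen). Ring A is oxygenated on four neighbouring carbons (O1 on C8a, OMe on C8, free OH on C7, OMe on C6), so only C5 carries hydrogen. C3 is the only stereocentre and is S. It has no stereogenic neighbour, bears one hydrogen, and lies between two methylene groups, C2 (bonded to O1) and C4 (bonded to C4a), which differ only at the second atom. The quinone is the fragile part: it is electrophilic and reducible, and the C3–H bond is vinylogously acidic through C1'=C6'–C5'=O, so base can epimerise C3 by way of a quinone methide tautomer. The ring A phenol (para to C4a) and both rings in their ether forms are tetra-oxygenated arenes that do not tolerate strong one-electron oxidants. The real difficulty is therefore the enantioselective creation of an isolated tertiary stereocentre without a directing neighbour, and its survival until the quinone is unveiled. The plan exploits the local symmetry about C3: if the hydrogen on C3 is replaced by a second CH2OH group, the C2 arm and the added arm become enantiotopic, and bonding one of the two oxygens (the future O1) to an iodine-bearing C8a of ring A closes ring C and fixes the configuration in a single event.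

## Logic of the disconnections

19 ⇒ 17 (through 18). No skeletal bond is cut. The two quinone carbonyls are taken back to benzyl-protected phenol oxygens and O7–H to O7–benzyl, so that forward three O–CH2Ph bonds are broken and the hydroquinone of 18 is oxidised. The reason is the lability of 19: the quinone is electrophilic and makes C3–H acidic, so it has to appear last and under neutral conditions. The gain is that every earlier intermediate is a robust polyether arene. The demand is that one hydrogenolysis clears three hindered ethers and that the oxidant takes the hydroquinone of 18 but not its ring A phenol.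

17 ⇒ 16 ⇒ 15. A carbon is added back on C3 (C3–CHO, then C3–CH2OH); forward, this C3–C bond is the one that is cut. With the extra arm, C3 is quaternary and flanked by two oxygenated methylene groups, which turns the making of an isolated tertiary centre into a choice between two like groups. Nothing is gained in atom count, but the centre can no longer epimerise and its origin becomes a desymmetrisation. The demand is an excision of the formyl group with retention at C3, in which C–H reductive elimination has to outrun β-hydride loss toward C2 and C4, and an oxidation of the neopentyl alcohol that spares both electron-rich rings.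

15 ⇒ 14. The O1–C8a bond is cut. This opens ring C, removes the only stereocentre and returns the achiral, prochiral diol 14 with iodine on C8a. The cut is placed here because it is the one bond whose formation can tell the two hydroxymethyl arms apart. The gain is one ring and one stereocentre. The demand is a chiral catalyst that reads the difference between the ring B aryl group and the ring A benzyl group on the prochiral carbon, and activation of a C–I bond flanked by OMe and CH2.

14 ⇒ 13 ⇒ 12 + 5. The two C–OH groups are taken back to ester carbons, then the C3–C4 bond is cut. This uses the natural polarity of a doubly stabilised carbanion at C3 and a benzylic electrophile at C4, and it divides the molecule into a ring A half and a ring B half of similar size. The demand is an SN2 reaction that creates a quaternary carbon between two ortho-substituted partners, and a reduction of two hindered esters that leaves the C–I bond intact and does not fragment the chain.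

12 ⇒ 10 + 11. The C3–C1' bond between ring B and the future C3 is cut. Ring B becomes a simple aryl bromide, and 11 supplies C2, C3 and the sacrificial carbon in one piece. The demand is an enolate arylation on an electron-rich bromide that carries an ortho alkoxy group.

5 ⇒ 4 ⇒ 3 ⇒ 2 ⇒ 1. The C–Br bond, the C8a–I bond and the O7–benzyl bond are removed and the benzylic carbon is returned to the aldehyde level. 1 already holds C4 as its formyl carbon and the 6,7,8-oxygen pattern with the free hydroxyl in the right place. Because 1 is symmetric, iodination at either free position gives the same C8a iodide. The demand is clean mono-iodination and a benzylic bromide that is made cold and used at once.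

10 ⇒ 9 ⇒ 7 ⇒ 6 (through 8). The C1'–Br bond, two O–benzyl bonds and one ring C–O bond are cut in turn. 6 brings three of the four ring B oxygens; para oxidation adds the fourth and gives the quinone level directly. 9 is symmetric, so bromination can give only one isomer. The demand is para-selective oxidation of a phenol and handling of the air-sensitive 8 without isolation.

## Other disconnections considered

Alternative 1: The cut removes C3–C1' after a temporary C4–O bond to the ring B oxygen on C2' has been added, which leads back to a pterocarpan. Forward, the chromene A1 (7-benzyloxy-6,8-dimethoxy-2H-chromene) would attack the quinone A2 (2,3-dimethoxy-1,4-benzoquinone, the same compound as 7) through C3 while A2 is held by a chiral tetravalent titanium Lewis acid (TiCl2(OiPr)2 with a TADDOL diol). The benzylic cation at C4, stabilised by O1 and by the para oxygen on C7, would be captured by the neighbouring quinone oxygen to give the cis-pterocarpan A3. Hydrogenolysis of A3 would cut the benzylic C4–O bond together with the benzyl ether and give 18, which goes on to 19.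
- In its favour: the stereocentre is made directly as the tertiary centre; no sacrificial carbon and no halogen are needed; ring B arrives with its final oxygen pattern. On step economy this route is clearly better than the chosen one (roughly eight operations against fourteen), and on convergence it is at least its equal. The later removal of the C4–O bond costs nothing, because it coincides with debenzylation; on that point the two plans are equal.
- Against it here: the chiral titanium reagent is needed in about stoichiometric amount and is moisture-sensitive. A2 is a doubly vinylogous ester, less electrophilic than the mono-alkoxyquinones for which this reaction type is established, and it offers two equivalent chelating sites. [2+2] and [5+2] cycloadditions compete with the [3+2] path, and the electron-rich styrene unit of A1 is prone to cationic oligomerisation.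
- Comparison: the face selection rests on a stepwise cationic addition through a freely rotating zwitterion, whereas the chosen plan decides the configuration in an intramolecular reaction inside a defined chelate. The chosen plan is longer, but each of its steps stands on firmer ground for this substitution pattern.

Alternative 2: The cut removes C3–C4 and the O1–C2 acyl bond of a 3-arylchroman-2-one. Forward, base would release the o-quinone methide A5 from the 2-(tosylmethyl)phenol A4. The isothiourea-bound ammonium enolate of the activated arylacetic acid A6 would add to the methylene of A5, and the phenoxide would then acylate and release the catalyst, giving the lactone A7. Reduction of A7 to the diol A8 and Mitsunobu closure would give 17.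
- In its favour: organocatalytic and catalytic in the chiral element; no transition metal; two ring bonds in one operation; tertiary centre made directly. In step count it is about equal to the chosen plan, since the C2 carbonyl has to be reduced out in two steps just as the extra carbon of the chosen plan is excised in two. It is better in that it avoids stoichiometric rhodium and a hindered aryl iodide.
- Against it here: the stereocentre of A7 is α to an aryl ester carbonyl and benzylic, so the base needed to release A5 can epimerise it. A5 has no substituent on its methylene, so it would be short-lived and prone to oligomerise. No stereocentre forms at C4, so induction rests on the enolate face alone.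
- Comparison: the chosen plan carries C3 as a quaternary centre that cannot epimerise up to the penultimate stage; on configurational security it is the better plan.

Alternative 3: The cut removes C4–C4a and O1–C8a at once. Forward, the aryl iodide A9 (iodine on the future C8a, hydrogen on the future C4a, OMe blocking the other ortho position) and the enantiopure bromo alcohol A10 would react under Pd(OAc)2, tri(2-furyl)phosphine, norbornene and Cs2CO3. The sequence is oxidative addition to zerovalent palladium, norbornene insertion and ortho C–H palladation, alkylation at C4a by the C–Br bond through tetravalent palladium, norbornene extrusion, and ipso C–O coupling with the hydroxyl. The product A11 is identical with 17.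
- In its favour: the annulation product needs no adjustment before the end-game, two operations fewer after ring closure than in the chosen plan, which makes it better on that count. The ring A partner is very simple. The stereocentre is carried in, is not acidic and is not touched. In convergence the two plans are equal.
- Against it here: the stereochemical problem is only moved into A10, whose preparation needs its own asymmetric step, so the overall count is about equal. The β-branched primary bromide would react slowly with the palladacycle. A10 can undergo intramolecular Williamson reaction under Cs2CO3 at the temperature required. C–O reductive elimination from a divalent aryl-palladium alkoxide with this phosphine is slow compared with β-hydride elimination of the alkoxide, which would end in hydrodehalogenation of A9.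
- Comparison: four organometallic events in a row have to stay on course here, whereas the chosen plan needs one alkoxide formation and one C–O bond formation at copper, helped by gem-disubstitution.

Key step: step 11

Assumption: the sense of induction of the copper–diamine catalyst cannot be deduced from the structure alone; the diamine enantiomer that delivers 15 is the one to be used.

## Route

Step 1
Reactants: 1 syringaldehyde (4-hydroxy-3,5-dimethoxybenzaldehyde)
Product: 2 4-(benzyloxy)-3,5-dimethoxybenzaldehyde
Conditions: BnBr, K2CO3, DMF, 60 °C
Reagents that add atoms: benzyl bromide, BrCc1ccccc1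
Why: Williamson O-benzylation; the hindered but acidic 2,6-dimethoxyphenoxide alkylates cleanly in DMF, and the benzyl ether should survive every later step until the final hydrogenolysis.

Step 2
Reactants: 2 4-(benzyloxy)-3,5-dimethoxybenzaldehyde
Product: 3 [4-(benzyloxy)-3,5-dimethoxyphenyl]methanol
Conditions: NaBH4, MeOH, 0 °C
Reagents that add atoms: none
Why: Hydride reduction of the aldehyde to the benzylic alcohol; nothing else in the molecule is reducible by NaBH4.

Step 3
Reactants: 3 [4-(benzyloxy)-3,5-dimethoxyphenyl]methanol
Product: 4 [4-(benzyloxy)-2-iodo-3,5-dimethoxyphenyl]methanol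
Conditions: I2, CF3CO2Ag, CHCl3, 0 °C to rt
Reagents that add atoms: iodine, II
Why: Electrophilic aromatic iodination with silver-activated iodine; the two free ring positions are equivalent, each is activated by an ortho and a para methoxy group, and the unactivated phenyl ring of the benzyl ether does not compete.

Step 4
Reactants: 4 [4-(benzyloxy)-2-iodo-3,5-dimethoxyphenyl]methanol
Product: 5 2-(benzyloxy)-5-(bromomethyl)-4-iodo-1,3-dimethoxybenzene (4-benzyloxy-2-iodo-3,5-dimethoxybenzyl bromide)
Conditions: PBr3, CH2Cl2, 0 °C
Reagents that add atoms: phosphorus tribromide, BrP(Br)Br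
Why: Conversion of the benzylic alcohol into the bromide (SN2 on the alkyl phosphite ester); the cold, non-basic conditions spare the aryl iodide and the ethers, and the bromide is used without storage.

Step 5
Reactants: 6 2,3-dimethoxyphenol
Product: 7 2,3-dimethoxy-1,4-benzoquinone
Conditions: (KSO3)2NO (2.2 equiv), aq. KH2PO4, acetone/H2O, 0 °C to rt
Reagents that add atoms: potassium nitrosodisulfonate, [K+].[K+].[O]N(S(=O)(=O)[O-])S(=O)(=O)[O-]
Why: Teuber oxidation; the nitroxyl radical abstracts the phenolic hydrogen and a second equivalent couples through oxygen at the unsubstituted para position, and collapse of that adduct should give the para-quinone.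

Step 6
Reactants: 7 2,3-dimethoxy-1,4-benzoquinone
Product: 9 1,4-bis(benzyloxy)-2,3-dimethoxybenzene, via 2,3-dimethoxyhydroquinone 8 (not isolated)
Conditions: Na2S2O4, EtOAc/H2O, rt; organic phase concentrated under N2; then BnBr, K2CO3, DMF, 60 °C
Reagents that add atoms: benzyl bromide, BrCc1ccccc1
Why: Dithionite reduction of the quinone followed at once by double Williamson benzylation of the air-sensitive hydroquinone; ring B thereby receives the same protecting group as ring A, so that one hydrogenolysis can serve both at the end.

Step 7
Reactants: 9 1,4-bis(benzyloxy)-2,3-dimethoxybenzene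
Product: 10 1,4-bis(benzyloxy)-5-bromo-2,3-dimethoxybenzene
Conditions: NBS (1.0 equiv), MeCN, 0 °C to rt, dark
Reagents that add atoms: N-bromosuccinimide, O=C1CCC(=O)N1Br
Why: Electrophilic aromatic bromination; the two free positions of 9 are equivalent and strongly activated, and one equivalent of reagent at low temperature should limit a second bromination and oxidative dealkylation.

Step 8
Reactants: 10 1,4-bis(benzyloxy)-5-bromo-2,3-dimethoxybenzene; 11 diethyl malonate
Product: 12 diethyl 2-[2,5-bis(benzyloxy)-3,4-dimethoxyphenyl]propanedioate
Conditions: Pd(dba)2 (3 mol%), P(t-Bu)3·HBF4 (6 mol%), K3PO4, toluene, 80 °C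
Reagents that add atoms: none
Why: Palladium-catalysed α-arylation of a malonate enolate; a bulky electron-rich trialkylphosphine is chosen because copper-mediated Hurtley-type coupling is unreliable for an electron-rich bromide with an ortho alkoxy group, and the mild phosphate base leaves the esters intact.

Step 9
Reactants: 12 diethyl 2-[2,5-bis(benzyloxy)-3,4-dimethoxyphenyl]propanedioate; 5 2-(benzyloxy)-5-(bromomethyl)-4-iodo-1,3-dimethoxybenzene
Product: 13 diethyl 2-[2,5-bis(benzyloxy)-3,4-dimethoxyphenyl]-2-{[4-(benzyloxy)-2-iodo-3,5-dimethoxyphenyl]methyl}propanedioate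
Conditions: NaH, DMF, 0 °C; then 5, 0 °C to rt
Reagents that add atoms: none
Why: SN2 alkylation of the stabilised sodium arylmalonate with a reactive benzylic bromide; this forms the C3–C4 bond and the quaternary carbon that becomes C3, and the aryl iodide is inert to the enolate.

Step 10
Reactants: 13 diethyl 2-[2,5-bis(benzyloxy)-3,4-dimethoxyphenyl]-2-{[4-(benzyloxy)-2-iodo-3,5-dimethoxyphenyl]methyl}propanedioate
Product: 14 2-[2,5-bis(benzyloxy)-3,4-dimethoxyphenyl]-2-{[4-(benzyloxy)-2-iodo-3,5-dimethoxyphenyl]methyl}propane-1,3-diol
Conditions: i-Bu2AlH (6 equiv), CH2Cl2, −78 to 0 °C; aq. KNaC4H4O6 work-up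
Reagents that add atoms: none
Why: Exhaustive ester reduction with an electrophilic aluminium hydride, chosen because it leaves the aryl C–I bond alone (unlike LiAlH4) and gives covalent aluminium alkoxides that resist retro-aldol loss of formaldehyde; the product is the achiral, prochiral 1,3-diol.

Step 11
Reactants: 14 2-[2,5-bis(benzyloxy)-3,4-dimethoxyphenyl]-2-{[4-(benzyloxy)-2-iodo-3,5-dimethoxyphenyl]methyl}propane-1,3-diol
Product: 15 {(3S)-7-(benzyloxy)-3-[2,5-bis(benzyloxy)-3,4-dimethoxyphenyl]-6,8-dimethoxy-3,4-dihydro-2H-chromen-3-yl}methanol
Conditions: CuI (10 mol%), C2-symmetric N,N'-dimethyl-1,2-diphenylethane-1,2-diamine (20 mol%) of the enantiomeric series that gives (3S)-15, Cs2CO3 (2 equiv), MeCN (0.02 M), 30 °C, argon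
Reagents that add atoms: none
Why: Ullmann-type copper/diamine-catalysed intramolecular O-arylation run as a desymmetrisation, a known reaction type for 2,2-disubstituted 2-(2-halobenzyl)propane-1,3-diols that gives 3,3-disubstituted chromans. Cs2CO3 and the diamine-bound monovalent copper convert either hydroxyl reversibly into a copper alkoxide; the C8a–I bond is then activated inside that complex (oxidative addition to a trivalent aryl-copper alkoxide held in a seven-membered chelate), and C–O reductive elimination forms O1–C8a and returns monovalent copper. Ring C thus closes as a six-membered ring by ipso substitution at the sp2 carbon C8a, exo with respect to the departing iodide, and the gem-disubstitution at C3 (Thorpe–Ingold effect) favours the closure. The new quaternary stereocentre C3 is set by the chiral ligand alone (catalyst control, Curtin–Hammett selection between the two rapidly exchanging diastereomeric alkoxides). The selectivity needed is enantiotopic-group selection together with intramolecular over intermolecular coupling. The substrate secures this in three ways: it has a single C–I bond, so only one arylation is possible; the ortho-benzyloxy aryl group is far bulkier than the CH2 tether, which gives the ligand a large steric contrast to read; and the alkoxide is held close to C8a, which with dilution suppresses oligomerisation. The product is quaternary at C3 and cannot racemise, and N-arylation of the secondary diamine, the main off-cycle process, is countered by low temperature and an excess of ligand over copper.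

Step 12
Reactants: 15 {(3S)-7-(benzyloxy)-3-[2,5-bis(benzyloxy)-3,4-dimethoxyphenyl]-6,8-dimethoxy-3,4-dihydro-2H-chromen-3-yl}methanol
Product: 16 (3R)-7-(benzyloxy)-3-[2,5-bis(benzyloxy)-3,4-dimethoxyphenyl]-6,8-dimethoxy-3,4-dihydro-2H-chromene-3-carbaldehyde
Conditions: Dess–Martin periodinane, CH2Cl2, 0 °C to rt
Reagents that add atoms: none
Why: Dess–Martin oxidation of the neopentyl primary alcohol under neutral, non-aqueous conditions; the α-carbon is quaternary, so neither epimerisation nor enolisation is possible, and the electron-rich rings are not attacked (the descriptor changes from S to R only because the CIP priorities change).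

Step 13
Reactants: 16 (3R)-7-(benzyloxy)-3-[2,5-bis(benzyloxy)-3,4-dimethoxyphenyl]-6,8-dimethoxy-3,4-dihydro-2H-chromene-3-carbaldehyde
Product: 17 (3S)-7-(benzyloxy)-3-[2,5-bis(benzyloxy)-3,4-dimethoxyphenyl]-6,8-dimethoxy-3,4-dihydro-2H-chromene
Conditions: RhCl(PPh3)3 (1.2 equiv), degassed xylene, 135 °C
Reagents that add atoms: none
Why: Tsuji–Wilkinson decarbonylation: oxidative addition of the aldehyde C–H bond to monovalent rhodium, CO de-insertion with retention at the migrating carbon and C–H reductive elimination on the same face should place hydrogen on C3 with retention, as is known for α-quaternary and α-aryl aldehydes. The rhodium complex is used in stoichiometric amount because the carbonyl complex formed is inert, and reductive elimination from the hindered tertiary alkyl rhodium hydride is expected to be faster than β-hydride loss toward C2 or C4.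

Step 14
Reactants: 17 (3S)-7-(benzyloxy)-3-[2,5-bis(benzyloxy)-3,4-dimethoxyphenyl]-6,8-dimethoxy-3,4-dihydro-2H-chromene
Product: 19 5-[(3S)-7-hydroxy-6,8-dimethoxy-3,4-dihydro-2H-chromen-3-yl]-2,3-dimethoxycyclohexa-2,5-diene-1,4-dione, via hydroquinone 18 (not isolated)
Conditions: H2 (1 atm), 10% Pd/C, EtOAc/MeOH, rt; filtration; then air, rt
Reagents that add atoms: none
Why: Hydrogenolysis of the three aryl benzyl ethers gives the hydroquinone, whose low oxidation potential should allow selective autoxidation to the para-quinone while the ring A monophenol, of much higher potential, is left alone. Air is preferred to FeCl3 for that reason, and the neutral medium avoids base-induced epimerisation of C3 through the quinone methide tautomer.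

## Compound list

1 | syringaldehyde (4-hydroxy-3,5-dimethoxybenzaldehyde) | COc1cc(C=O)cc(OC)c1O | starting material
2 | 4-(benzyloxy)-3,5-dimethoxybenzaldehyde | COc1cc(C=O)cc(OC)c1OCc1ccccc1 | intermediate
3 | [4-(benzyloxy)-3,5-dimethoxyphenyl]methanol | COc1cc(CO)cc(OC)c1OCc1ccccc1 | intermediate
4 | [4-(benzyloxy)-2-iodo-3,5-dimethoxyphenyl]methanol | OCc1cc(OC)c(OCc2ccccc2)c(OC)c1I | intermediate
5 | 2-(benzyloxy)-5-(bromomethyl)-4-iodo-1,3-dimethoxybenzene | BrCc1cc(OC)c(OCc2ccccc2)c(OC)c1I | intermediate
6 | 2,3-dimethoxyphenol | COc1cccc(O)c1OC | starting material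
7 | 2,3-dimethoxy-1,4-benzoquinone | COC1=C(OC)C(=O)C=CC1=O | intermediate
8 | 2,3-dimethoxybenzene-1,4-diol | COc1c(O)ccc(O)c1OC | intermediate
9 | 1,4-bis(benzyloxy)-2,3-dimethoxybenzene | COc1c(OCc2ccccc2)ccc(OCc2ccccc2)c1OC | intermediate
10 | 1,4-bis(benzyloxy)-5-bromo-2,3-dimethoxybenzene | COc1c(OC)c(OCc2ccccc2)cc(Br)c1OCc1ccccc1 | intermediate
11 | diethyl malonate | CCOC(=O)CC(=O)OCC | starting material
12 | diethyl 2-[2,5-bis(benzyloxy)-3,4-dimethoxyphenyl]propanedioate | CCOC(=O)C(C(=O)OCC)c1cc(OCc2ccccc2)c(OC)c(OC)c1OCc1ccccc1 | intermediate
13 | diethyl 2-[2,5-bis(benzyloxy)-3,4-dimethoxyphenyl]-2-{[4-(benzyloxy)-2-iodo-3,5-dimethoxyphenyl]methyl}propanedioate | CCOC(=O)C(Cc1cc(OC)c(OCc2ccccc2)c(OC)c1I)(C(=O)OCC)c1cc(OCc2ccccc2)c(OC)c(OC)c1OCc1ccccc1 | intermediate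
14 | 2-[2,5-bis(benzyloxy)-3,4-dimethoxyphenyl]-2-{[4-(benzyloxy)-2-iodo-3,5-dimethoxyphenyl]methyl}propane-1,3-diol | OCC(CO)(Cc1cc(OC)c(OCc2ccccc2)c(OC)c1I)c1cc(OCc2ccccc2)c(OC)c(OC)c1OCc1ccccc1 | intermediate
15 | {(3S)-7-(benzyloxy)-3-[2,5-bis(benzyloxy)-3,4-dimethoxyphenyl]-6,8-dimethoxy-3,4-dihydro-2H-chromen-3-yl}methanol | COc1c(OC)c(OCc2ccccc2)cc([C@@]2(CO)COc3c(cc(OC)c(OCc4ccccc4)c3OC)C2)c1OCc1ccccc1 | intermediate
16 | (3R)-7-(benzyloxy)-3-[2,5-bis(benzyloxy)-3,4-dimethoxyphenyl]-6,8-dimethoxy-3,4-dihydro-2H-chromene-3-carbaldehyde | COc1c(OC)c(OCc2ccccc2)cc([C@@]2(C=O)COc3c(cc(OC)c(OCc4ccccc4)c3OC)C2)c1OCc1ccccc1 | intermediate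
17 | (3S)-7-(benzyloxy)-3-[2,5-bis(benzyloxy)-3,4-dimethoxyphenyl]-6,8-dimethoxy-3,4-dihydro-2H-chromene | COc1c(OC)c(OCc2ccccc2)cc([C@H]2COc3c(cc(OC)c(OCc4ccccc4)c3OC)C2)c1OCc1ccccc1 | intermediate
18 | (3S)-3-(2,5-dihydroxy-3,4-dimethoxyphenyl)-6,8-dimethoxy-3,4-dihydro-2H-chromen-7-ol | COc1c(OC)c(O)cc([C@H]2COc3c(cc(OC)c(O)c3OC)C2)c1O | intermediate
19 | 5-[(3S)-7-hydroxy-6,8-dimethoxy-3,4-dihydro-2H-chromen-3-yl]-2,3-dimethoxycyclohexa-2,5-diene-1,4-dione | COC1=C(OC)C(=O)C([C@H]2COc3c(cc(OC)c(O)c3OC)C2)=CC1=O | target

## Step count and least certain steps

Total step count: 14. Longest linear sequence: 10 steps (steps 5 to 14 from 6; the ring A branch from 1, steps 1 to 4 and 9 to 14, is equally long).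

Step 11 (key step). The most likely failure is poor discrimination between the two enantiotopic hydroxymethyl arms, because both substituents on the prochiral carbon are large and the C–I bond, flanked by OMe and CH2, may need more heat than the selectivity can bear. Slow aryl iodide activation, N-arylation of the ligand and hydrodeiodination are the other risks. Fallback, setting out from 14 and returning at 15: the stereocentre is set by an enzyme before the ring is closed. A lipase (Burkholderia cepacia lipase, vinyl acetate, t-BuOMe; an enzyme of the required preference to be found by screening) would acetylate one arm to give (2S)-2-[2,5-bis(benzyloxy)-3,4-dimethoxyphenyl]-2-{[4-(benzyloxy)-2-iodo-3,5-dimethoxyphenyl]methyl}-3-hydroxypropyl acetate F1. Because base-induced acyl migration between the arms would racemise F1, its free hydroxyl is silylated (t-BuMe2SiCl, imidazole, DMF) to the silyl ether acetate F2, and the acetate is removed (K2CO3, MeOH) to give the mono-silyl ether alcohol F3. F3 is then cyclised with an achiral catalyst (CuI, 1,10-phenanthroline, Cs2CO3, toluene, 100 °C) to the silyl-protected chroman F4, and Bu4NF in THF releases 15.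

Step 13. The risks are β-hydride loss from the tertiary alkyl rhodium hydride toward C2 or C4, partial loss of configuration by homolysis of the benzylic rhodium–carbon bond at the temperature needed, and sluggish C–H oxidative addition at the hindered formyl group. Fallback, setting out from 12 and 5 and returning at 17: the tertiary centre is made directly with a chiral auxiliary, so that no carbon has to be excised. Saponification and decarboxylation of 12 (KOH, aqueous EtOH, then acid and warming) would give 2-[2,5-bis(benzyloxy)-3,4-dimethoxyphenyl]acetic acid F5. Acylation of lithiated (4S)-4-benzyl-1,3-oxazolidin-2-one through the pivaloyl mixed anhydride gives the imide F6. Evans alkylation (NaN(SiMe3)2, THF, −78 °C, then 5), in which the benzyl group of the auxiliary shields one face of the chelated Z-enolate, gives the (2S)-alkylated imide F7. LiBH4 (Et2O, H2O, 0 °C) cleaves the auxiliary to (2S)-2-[2,5-bis(benzyloxy)-3,4-dimethoxyphenyl]-3-[4-(benzyloxy)-2-iodo-3,5-dimethoxyphenyl]propan-1-ol F8, and an achiral intramolecular O-arylation (CuI, 1,10-phenanthroline, Cs2CO3, toluene, 110 °C) closes ring C to 17. This fallback also bypasses steps 10 to 12.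

Step 8. The risks are slow oxidative addition and slow reductive elimination at an electron-rich aryl group with an ortho benzyloxy substituent, protodebromination, and loss of one ester group from the product at the reaction temperature. Fallback, setting out from 10, 5 and 11 and returning at 13: the polarity is reversed and the order of the two C–C bond formations is exchanged. Bromine–lithium exchange on 10 (n-BuLi, THF, −78 °C) and quenching with B(OiPr)3 would give [2,5-bis(benzyloxy)-3,4-dimethoxyphenyl]boronic acid F9. Separately, 5 alkylates an excess of the sodium salt of 11 to give diethyl 2-{[4-(benzyloxy)-2-iodo-3,5-dimethoxyphenyl]methyl}propanedioate F10. Boron–lead exchange on F9 (Pb(OAc)4, catalytic Hg(OAc)2, CHCl3, 40 °C) gives the aryllead triacetate F11, which arylates the sodium enolate of F10 in CHCl3/pyridine (Pinhey arylation) to give 13 directly.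

Step 14. The risks are incomplete hydrogenolysis of the two hindered benzyl ethers (catalyst poisoning by traces of phosphine or rhodium carried over from step 13), over-oxidation at the ring A phenol if the autoxidation has to be forced, and epimerisation of C3 if the medium becomes basic. Fallback, setting out from 17 and returning at 19: the ethers are cleaved by a Lewis acid instead of hydrogen (BCl3, pentamethylbenzene as cation scavenger, CH2Cl2, −78 °C), and 18 is isolated under argon. It is then oxidised by redox exchange with one equivalent of 1,4-benzoquinone (CH2Cl2, rt), a two-electron hydrogen transfer that is thermodynamically able to oxidise the electron-rich hydroquinone but not a monophenol. No new compound arises on this path.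

## Further compounds

F1 | step 11 | (2S)-2-[2,5-bis(benzyloxy)-3,4-dimethoxyphenyl]-2-{[4-(benzyloxy)-2-iodo-3,5-dimethoxyphenyl]methyl}-3-hydroxypropyl acetate | CC(=O)OC[C@@](CO)(Cc1cc(OC)c(OCc2ccccc2)c(OC)c1I)c1cc(OCc2ccccc2)c(OC)c(OC)c1OCc1ccccc1
F2 | step 11 | (2R)-2-[2,5-bis(benzyloxy)-3,4-dimethoxyphenyl]-2-{[4-(benzyloxy)-2-iodo-3,5-dimethoxyphenyl]methyl}-3-{[tert-butyl(dimethyl)silyl]oxy}propyl acetate | CC(=O)OC[C@@](CO[Si](C)(C)C(C)(C)C)(Cc1cc(OC)c(OCc2ccccc2)c(OC)c1I)c1cc(OCc2ccccc2)c(OC)c(OC)c1OCc1ccccc1
F3 | step 11 | (2R)-2-[2,5-bis(benzyloxy)-3,4-dimethoxyphenyl]-2-{[4-(benzyloxy)-2-iodo-3,5-dimethoxyphenyl]methyl}-3-{[tert-butyl(dimethyl)silyl]oxy}propan-1-ol | OC[C@@](CO[Si](C)(C)C(C)(C)C)(Cc1cc(OC)c(OCc2ccccc2)c(OC)c1I)c1cc(OCc2ccccc2)c(OC)c(OC)c1OCc1ccccc1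
F4 | step 11 | tert-butyl({(3R)-7-(benzyloxy)-3-[2,5-bis(benzyloxy)-3,4-dimethoxyphenyl]-6,8-dimethoxy-3,4-dihydro-2H-chromen-3-yl}methoxy)dimethylsilane | COc1c(OC)c(OCc2ccccc2)cc([C@@]2(CO[Si](C)(C)C(C)(C)C)COc3c(cc(OC)c(OCc4ccccc4)c3OC)C2)c1OCc1ccccc1
F5 | step 13 | 2-[2,5-bis(benzyloxy)-3,4-dimethoxyphenyl]acetic acid | OC(=O)Cc1cc(OCc2ccccc2)c(OC)c(OC)c1OCc1ccccc1
F6 | step 13 | (4S)-4-benzyl-3-{[2,5-bis(benzyloxy)-3,4-dimethoxyphenyl]acetyl}-1,3-oxazolidin-2-one | O=C(Cc1cc(OCc2ccccc2)c(OC)c(OC)c1OCc1ccccc1)N1[C@@H](Cc2ccccc2)COC1=O
F7 | step 13 | (4S)-4-benzyl-3-{(2S)-2-[2,5-bis(benzyloxy)-3,4-dimethoxyphenyl]-3-[4-(benzyloxy)-2-iodo-3,5-dimethoxyphenyl]propanoyl}-1,3-oxazolidin-2-one | O=C([C@@H](Cc1cc(OC)c(OCc2ccccc2)c(OC)c1I)c1cc(OCc2ccccc2)c(OC)c(OC)c1OCc1ccccc1)N1[C@@H](Cc2ccccc2)COC1=O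
F8 | step 13 | (2S)-2-[2,5-bis(benzyloxy)-3,4-dimethoxyphenyl]-3-[4-(benzyloxy)-2-iodo-3,5-dimethoxyphenyl]propan-1-ol | OC[C@@H](Cc1cc(OC)c(OCc2ccccc2)c(OC)c1I)c1cc(OCc2ccccc2)c(OC)c(OC)c1OCc1ccccc1
F9 | step 8 | [2,5-bis(benzyloxy)-3,4-dimethoxyphenyl]boronic acid | OB(O)c1cc(OCc2ccccc2)c(OC)c(OC)c1OCc1ccccc1
F10 | step 8 | diethyl 2-{[4-(benzyloxy)-2-iodo-3,5-dimethoxyphenyl]methyl}propanedioate | CCOC(=O)C(Cc1cc(OC)c(OCc2ccccc2)c(OC)c1I)C(=O)OCC
F11 | step 8 | [2,5-bis(benzyloxy)-3,4-dimethoxyphenyl]lead triacetate | CC(=O)O[Pb](OC(C)=O)(OC(C)=O)c1cc(OCc2ccccc2)c(OC)c(OC)c1OCc1ccccc1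
F0 | step 14 | none | none
A1 | alternative 1 | 7-(benzyloxy)-6,8-dimethoxy-2H-chromene | C1=Cc2cc(OC)c(OCc3ccccc3)c(OC)c2OC1
A2 | alternative 1 | 2,3-dimethoxy-1,4-benzoquinone (identical with 7) | COC1=C(OC)C(=O)C=CC1=O
A3 | alternative 1 | cis-(6aS,11aS)-3-(benzyloxy)-2,4,9,10-tetramethoxypterocarpan-8-ol | COc1c(OC)c(O)cc2c1O[C@@H]1c3cc(OC)c(OCc4ccccc4)c(OC)c3OC[C@H]21
A4 | alternative 2 | 3-(benzyloxy)-2,4-dimethoxy-6-{[(4-methylphenyl)sulfonyl]methyl}phenol | Cc1ccc(cc1)S(=O)(=O)Cc1cc(OC)c(OCc2ccccc2)c(OC)c1O
A5 | alternative 2 | 3-(benzyloxy)-2,4-dimethoxy-6-methylidenecyclohexa-2,4-dien-1-one | C=C1C=C(OC)C(OCc2ccccc2)=C(OC)C1=O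
A6 | alternative 2 | 2-[2,5-bis(benzyloxy)-3,4-dimethoxyphenyl]acetic acid (identical with F5) | OC(=O)Cc1cc(OCc2ccccc2)c(OC)c(OC)c1OCc1ccccc1
A7 | alternative 2 | (3S)-7-(benzyloxy)-3-[2,5-bis(benzyloxy)-3,4-dimethoxyphenyl]-6,8-dimethoxy-3,4-dihydro-2H-chromen-2-one | O=C1Oc2c(OC)c(OCc3ccccc3)c(OC)cc2C[C@H]1c1cc(OCc2ccccc2)c(OC)c(OC)c1OCc1ccccc1
A8 | alternative 2 | (2S)-2-[2,5-bis(benzyloxy)-3,4-dimethoxyphenyl]-3-[4-(benzyloxy)-2-hydroxy-3,5-dimethoxyphenyl]propan-1-ol | OC[C@@H](Cc1cc(OC)c(OCc2ccccc2)c(OC)c1O)c1cc(OCc2ccccc2)c(OC)c(OC)c1OCc1ccccc1
A9 | alternative 3 | 2-(benzyloxy)-4-iodo-1,3-dimethoxybenzene | COc1ccc(I)c(OC)c1OCc1ccccc1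
A10 | alternative 3 | (2S)-2-[2,5-bis(benzyloxy)-3,4-dimethoxyphenyl]-3-bromopropan-1-ol | OC[C@@H](CBr)c1cc(OCc2ccccc2)c(OC)c(OC)c1OCc1ccccc1
A11 | alternative 3 | (3S)-7-(benzyloxy)-3-[2,5-bis(benzyloxy)-3,4-dimethoxyphenyl]-6,8-dimethoxy-3,4-dihydro-2H-chromene (identical with 17) | COc1c(OC)c(OCc2ccccc2)cc([C@H]2COc3c(cc(OC)c(OCc4ccccc4)c3OC)C2)c1OCc1ccccc1
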